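**Retrosynthetic overview**
- Feature: in ring A (the 2-hydroxy-6-methoxyphenyl ring) the ketone-bearing carbon C1 sits between the two oxygen-bearing carbons C2 and C6. This O–C2–C1(acyl)–C6–O triad is read as the acetal carbon of 1,1-dimethoxyethene joined to C3 and C4 of a 3-acyl-4-methoxy-2-pyrone.
- Last disconnection: both phenols are unmasked together from the 2,6-dimethoxyphenyl ketone that still carries the ring B benzyl ether. Its two OMe groups are equivalent, so cleaving one of them cannot give isomers.
- Key disconnection: ring A is cut at C1–C2 and C3–C4. This leads back to the acylpyrone (four ring carbons) and the ketene acetal (two ring carbons), with CO2 and MeOH expelled in the forward direction.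
- The acylpyrone comes from 4-hydroxy-2-pyrone by C3-acylation with 9-(4-(benzyloxy)phenyl)nonanoic acid followed by O-methylation. The acid comes from a C8 phosphonium salt and 4-(benzyloxy)benzaldehyde by Wittig reaction and alkene hydrogenation.
- Ring order: ring B and the pyrone ring are bought. Ring A is the only ring made, and it is made out of the pyrone ring.

Key step: step 6

Assumption: 4-hydroxy-2H-pyran-2-one and 1,1-dimethoxyethene are taken as catalogue compounds. The Wittig alkene is drawn as its Z isomer, although its geometry has no bearing because step 3 removes it. The target has no stereocentre.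

**Step 1**
Reactants: 1 8-bromooctanoic acid
Product: 2 (7-carboxyheptyl)triphenylphosphonium bromide
Conditions: PPh3 (1.05 equiv), MeCN, reflux, 36 h; trituration with Et2O
Reagents that add atoms: triphenylphosphine, c1ccc(cc1)P(c1ccccc1)c1ccccc1
Why: SN2 alkylation of triphenylphosphine by the primary bromide (phosphonium salt formation) should proceed in polar MeCN without touching the free acid, and the salt is purified by trituration.

**Step 2**
Reactants: 2 (7-carboxyheptyl)triphenylphosphonium bromide; 3 4-(benzyloxy)benzaldehyde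
Product: 5 (Z)-9-(4-(benzyloxy)phenyl)non-8-enoic acid, via sodium carboxylate ylide 4 (not isolated)
Conditions: NaN(SiMe3)2 (2.2 equiv), THF, 0 °C, 45 min; then 3, −78 °C → rt; 1 M HCl work-up
Reagents that add atoms: none
Why: Wittig olefination, in which two equivalents of base give the unstabilised carboxylate ylide 4 that should add to the non-enolisable aldehyde 3 to give mainly the Z alkene, a geometry that step 3 erases.

**Step 3**
Reactants: 5 (Z)-9-(4-(benzyloxy)phenyl)non-8-enoic acid
Product: 6 9-(4-(benzyloxy)phenyl)nonanoic acid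
Conditions: H2 (1–3 atm), RhCl(PPh3)3 (5 mol %), toluene/EtOH 1:1, 40 °C
Reagents that add atoms: none
Why: Homogeneous hydrogenation with RhCl(PPh3)3 should saturate the unhindered 1,2-disubstituted alkene and, unlike Pd/C, offers no pathway for hydrogenolysis of the aryl benzyl ether.

**Step 4**
Reactants: 6 9-(4-(benzyloxy)phenyl)nonanoic acid; 7 4-hydroxy-2H-pyran-2-one
Product: 9 3-(9-(4-(benzyloxy)phenyl)nonanoyl)-4-hydroxy-2H-pyran-2-one, via pyron-4-yl ester 8 (not isolated)
Conditions: DCC (1.1 equiv), DMAP (0.3 equiv), toluene, rt, 2 h, then 80 °C, 12 h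
Reagents that add atoms: none
Why: Steglich-type activation first esterifies the acidic 4-OH to give 8, and DMAP then carries the acyl group from O4 to the nucleophilic C3 (Fries-type O-to-C acyl migration known for 4-hydroxy-2-pyrones), the hydrogen-bonded tricarbonyl 9 being the thermodynamic sink.

**Step 5**
Reactants: 9 3-(9-(4-(benzyloxy)phenyl)nonanoyl)-4-hydroxy-2H-pyran-2-one
Product: 10 3-(9-(4-(benzyloxy)phenyl)nonanoyl)-4-methoxy-2H-pyran-2-one
Conditions: Me2SO4 (1.3 equiv), K2CO3 (1.5 equiv), dry acetone, reflux
Reagents that add atoms: dimethyl sulfate, COS(=O)(=O)OC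
Why: Williamson-type O-alkylation of the potassium salt of the vinylogous acid with the hard electrophile Me2SO4, the standard passage from 4-hydroxy- to 4-methoxy-2-pyrones, should place the methyl group on O4 and keep the 2-pyrone form, while K2CO3 is too weak to enolise the side-chain CH2.

**Step 6**
Reactants: 10 3-(9-(4-(benzyloxy)phenyl)nonanoyl)-4-methoxy-2H-pyran-2-one; 11 1,1-dimethoxyethene
Product: 14 9-(4-(benzyloxy)phenyl)-1-(2,6-dimethoxyphenyl)nonan-1-one, via bicyclic lactone 12 (not isolated), via trimethoxycyclohexadiene 13 (not isolated)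
Conditions: 11 (8 equiv, added in portions), mesitylene, base-washed sealed tube, 140 °C, 24–48 h
Reagents that add atoms: none
Why: The pyrone diene C3=C4–C5=C6, made electron-poor by the lactone carbonyl and the C3 ketone, should take up the electron-rich alkene of 11 in an intermolecular, strongly asynchronous inverse-demand [4+2] cycloaddition that closes the six-membered carbocycle of 12 by forming the C6–CH2 and C3–C(OMe)2 bonds. Lactone 12 then loses CO2 by retro-[4+2] cleavage to diene 13, and 13 loses methanol across its C(OMe)2–CH2 unit, so that pyrone C3, C4, C5 and C6 together with the two carbons of 11 become ring A. The closest known reaction type is the inverse-demand Diels–Alder/decarboxylation/aromatisation sequence of 3-acyl- and 3-alkoxycarbonyl-2-pyrones with 1,1-dialkoxyethenes, which gives ortho-alkoxyaryl carbonyl compounds; the donor at C4 lies outside that demonstrated scope and, with the twist it forces on the ketone, should slow the reaction, hence the excess of 11 and the high temperature. The selectivity needed is regiochemical: the nucleophilic CH2 of 11 must bond to C6, the unhindered CH terminus of the vinylogous acceptor, and not to C4, which is shielded and electronically damped by its methoxy group, so that the acetal carbon ends next to the acyl-bearing carbon. The two bridgehead stereocentres of 12 are formed as a racemate and vanish on aromatisation, so no stereocontrol is required.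

**Step 7**
Reactants: 14 9-(4-(benzyloxy)phenyl)-1-(2,6-dimethoxyphenyl)nonan-1-one
Product: 16 1-(2-hydroxy-6-methoxyphenyl)-9-(4-hydroxyphenyl)nonan-1-one (CNP0117926.0), via bis(dichloroboryloxy) ketone 15 (not isolated)
Conditions: BCl3 (1 M in CH2Cl2, 3.5 equiv), pentamethylbenzene (3 equiv), CH2Cl2, −78 → 0 °C; then H2O
Reagents that add atoms: none
Why: Lewis-acid ether cleavage, in which BCl3 bound to the ketone oxygen reaches only a flanking OMe and, once one methyl has left as MeCl, the six-membered O–B–O chelate of 15 ties up the carbonyl so that the second, equivalent OMe should stay, while BCl3 with pentamethylbenzene as a non-basic benzyl-cation trap is the known low-temperature debenzylation of aryl benzyl ethers.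

**Compound list**
1 | 8-bromooctanoic acid | OC(=O)CCCCCCCBr | starting material
2 | (7-carboxyheptyl)triphenylphosphonium bromide | [Br-].OC(=O)CCCCCCC[P+](c1ccccc1)(c1ccccc1)c1ccccc1 | intermediate
3 | 4-(benzyloxy)benzaldehyde | O=Cc1ccc(OCc2ccccc2)cc1 | starting material
4 | sodium 8-(triphenyl-λ5-phosphanylidene)octanoate (in situ) | [Na+].[O-]C(=O)CCCCCCC=P(c1ccccc1)(c1ccccc1)c1ccccc1 | intermediate
5 | (Z)-9-(4-(benzyloxy)phenyl)non-8-enoic acid | OC(=O)CCCCCC/C=C\c1ccc(OCc2ccccc2)cc1 | intermediate
6 | 9-(4-(benzyloxy)phenyl)nonanoic acid | OC(=O)CCCCCCCCc1ccc(OCc2ccccc2)cc1 | intermediate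
7 | 4-hydroxy-2H-pyran-2-one | O=c1cc(O)cco1 | starting material
8 | 2-oxo-2H-pyran-4-yl 9-(4-(benzyloxy)phenyl)nonanoate (in situ) | O=c1cc(OC(=O)CCCCCCCCc2ccc(OCc3ccccc3)cc2)cco1 | intermediate
9 | 3-(9-(4-(benzyloxy)phenyl)nonanoyl)-4-hydroxy-2H-pyran-2-one | O=c1occc(O)c1C(=O)CCCCCCCCc1ccc(OCc2ccccc2)cc1 | intermediate
10 | 3-(9-(4-(benzyloxy)phenyl)nonanoyl)-4-methoxy-2H-pyran-2-one | COc1ccoc(=O)c1C(=O)CCCCCCCCc1ccc(OCc2ccccc2)cc1 | intermediate
11 | 1,1-dimethoxyethene | C=C(OC)OC | starting material
12 | rac-4-(9-(4-(benzyloxy)phenyl)nonanoyl)-5,8,8-trimethoxy-2-oxabicyclo[2.2.2]oct-5-en-3-one (in situ; bridgeheads fixed relative to each other by the bicycle) | O=C1OC2C=C(OC)C1(C(=O)CCCCCCCCc1ccc(OCc3ccccc3)cc1)C(OC)(OC)C2 | intermediate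
13 | 9-(4-(benzyloxy)phenyl)-1-(2,6,6-trimethoxycyclohexa-1,3-dien-1-yl)nonan-1-one (in situ) | COC1=C(C(=O)CCCCCCCCc2ccc(OCc3ccccc3)cc2)C(OC)(OC)CC=C1 | intermediate
14 | 9-(4-(benzyloxy)phenyl)-1-(2,6-dimethoxyphenyl)nonan-1-one | COc1cccc(OC)c1C(=O)CCCCCCCCc1ccc(OCc2ccccc2)cc1 | intermediate
15 | 1-(2-(dichloroboryloxy)-6-methoxyphenyl)-9-(4-(dichloroboryloxy)phenyl)nonan-1-one (in situ; ring A boron also bound to the ketone oxygen) | COc1cccc(OB(Cl)Cl)c1C(=O)CCCCCCCCc1ccc(OB(Cl)Cl)cc1 | intermediate
16 | 1-(2-hydroxy-6-methoxyphenyl)-9-(4-hydroxyphenyl)nonan-1-one | COc1cccc(O)c1C(=O)CCCCCCCCc1ccc(O)cc1 | target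

**Total step count:** 7
**Longest linear sequence:** 7 (1 → 2 → 5 → 6 → 9 → 10 → 14 → 16)

**Steps most likely to fail**

**Step 6.**
- What may go wrong: the cycloaddition may stall, because the C4 donor raises the diene LUMO and turns the C3 ketone out of conjugation while 11 is consumed by thermal oligomerisation. The CH2 terminus of 11 may also add at C4 with loss of methoxide, or across the O=C–C3=C4 heterodiene.
- Fallback (sets out from 6, returns at 14): ring A is bought instead of built. Acid 6 is coupled with MeNHOMe·HCl (EDC·HCl, Et3N, CH2Cl2) to 9-(4-(benzyloxy)phenyl)-N-methoxy-N-methylnonanamide F1. 1,3-Dimethoxybenzene is lithiated between its two methoxy groups (n-BuLi, THF, 0 °C, directed ortho-metalation) to (2,6-dimethoxyphenyl)lithium F2. F2 adds once to F1 (Weinreb ketone synthesis, −78 → 0 °C) and should give 14 on acidic work-up.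

**Step 5.**
- What may go wrong: methylation may go to the wrong site of the ambident tricarbonyl anion (the lactone carbonyl oxygen, the side-chain enol oxygen or C3). The chelated enol may also resist alkylation.
- Fallback (sets out from 6 and 7, returns at 10): methylation and acylation change places, so the methyl group is introduced while only one enol is present.
  - Acid 6 is taken through the Weinreb amide F1, made as above, and i-Bu2AlH (THF, −78 °C) to 9-(4-(benzyloxy)phenyl)nonanal F3.
  - Pyrone 7 is methylated (Me2SO4, K2CO3, acetone) to 4-methoxy-2H-pyran-2-one F4.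
  - F4 is deprotonated at C3, the position flanked by the lactone carbonyl and the methoxy group (n-BuLi, THF, −78 °C), to (4-methoxy-2-oxo-2H-pyran-3-yl)lithium F5.
  - Addition of F5 to F3 should give racemic 3-(9-(4-(benzyloxy)phenyl)-1-hydroxynonyl)-4-methoxy-2H-pyran-2-one F6.
  - Oxidation of F6 with Dess–Martin periodinane (CH2Cl2, rt) delivers 10.

**Step 7.**
- What may go wrong: the excess Lewis acid needed for debenzylation may also cleave the second ortho methyl ether. Benzyl transfer to the electron-rich rings may outrun the scavenger.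
- Fallback (sets out from 14, returns at 16): the two deprotections are separated and carried out by unrelated mechanisms. Hydrogenolysis (H2, 1 atm, Pd/C, EtOAc, rt) removes the benzyl group and should leave the hindered, non-conjugated ketone untouched, giving 1-(2,6-dimethoxyphenyl)-9-(4-hydroxyphenyl)nonan-1-one F7. MgI2 etherate (toluene/Et2O, 80 °C), a chelation-controlled iodide demethylation specific for a methoxy group ortho to a carbonyl, then removes one methyl group to give 16.

**Further compounds**
F1 | step 6 | 9-(4-(benzyloxy)phenyl)-N-methoxy-N-methylnonanamide | CON(C)C(=O)CCCCCCCCc1ccc(OCc2ccccc2)cc1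
F2 | step 6 | (2,6-dimethoxyphenyl)lithium | [Li]c1c(OC)cccc1OC
F3 | step 5 | 9-(4-(benzyloxy)phenyl)nonanal | O=CCCCCCCCCc1ccc(OCc2ccccc2)cc1
F4 | step 5 | 4-methoxy-2H-pyran-2-one | COc1ccoc(=O)c1
F5 | step 5 | (4-methoxy-2-oxo-2H-pyran-3-yl)lithium | [Li]c1c(OC)ccoc1=O
F6 | step 5 | rac-3-(9-(4-(benzyloxy)phenyl)-1-hydroxynonyl)-4-methoxy-2H-pyran-2-one | COc1ccoc(=O)c1C(O)CCCCCCCCc1ccc(OCc2ccccc2)cc1
F7 | step 7 | 1-(2,6-dimethoxyphenyl)-9-(4-hydroxyphenyl)nonan-1-one | COc1cccc(OC)c1C(=O)CCCCCCCCc1ccc(O)cc1
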